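The earlier runs and the new flask come from a simulation for an exercise, noise included.

Count the hours that converted substrate spends beside partner: Tuesday's and Sunday's run on equal clocks but differ in that count.

| flask | substrate | partner | remark | time |
|---|---|---|---|---|
| green | 0.10 M | 0.15 M | run made earlier |  |
| blue | 0.10 M | 0.10 M | run made earlier |  |
| violet | 0.10 M | 0.22 M | run made earlier |  |
| amber | 0.15 M | 0.15 M | run made earlier |  |
| Saturday's | 0.10 M | 0.150 M | one stirred flow tank at steady state, fed with the mixture as stated, mean residence time 8.0 h |  |
| Sunday's | 0.10 M | 0.150 M (fed, over 6.40 h) | a stirred flask in which partner is dosed at a steady rate over 6.40 h without added volume, worked up at 8.0 h | 8.0 h |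
| Monday's | 0.10 M (fed, over 6.40 h) | 0.150 M | all but substrate at the start; substrate goes in evenly over 6.40 h, the run ends at 8.0 h | 8.0 h |
| Tuesday's | 0.10 M | 0.150 M | a closed flask charged with all of it at once and left for 8.0 h | 8.0 h |

| run | time / h | intermediate / % | product / % |
|---|---|---|---|
| green | 0.417 | 12 | 0 |
| green | 1.33 | 32 | 3 |
| green | 2.50 | 47 | 7 |
| green | 3.00 | 53 | 10 |
| green | 5.00 | 57 | 21 |
| green | 6.00 | 64 | 25 |
| green | 8.00 | 63 | 30 |
| blue | 1.00 | 29 | 0 |
| blue | 2.00 | 46 | 5 |
| blue | 3.00 | 55 | 7 |
| blue | 4.00 | 60 | 9 |
| blue | 5.00 | 66 | 11 |
| blue | 6.00 | 68 | 12 |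
| violet | 0.333 | 10 | 0 |
| violet | 1.00 | 24 | 3 |
| violet | 2.00 | 40 | 8 |
| violet | 3.00 | 45 | 14 |
| violet | 4.00 | 54 | 19 |
| violet | 5.00 | 55 | 25 |
| violet | 6.00 | 54 | 26 |
| amber | 1.33 | 32 | 0 |
| amber | 2.50 | 50 | 6 |
| amber | 4.00 | 52 | 10 |
| amber | 5.00 | 59 | 19 |
| amber | 6.00 | 65 | 21 |

(readings scatter by 2 percentage points)

- the stated concentrations are those of everything mixed, before any reaction; amounts are the same in each set-up
- the earlier runs were read with a standard deviation of 2 percentage points
- the feed brings no volume worth counting
- the earlier runs were made in a closed, stirred flask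

- the set-up with the highest amount of intermediate at the outlet or at the end, in percent of the substrate put in ("none" if the first two lie within 2 percentage points) (Saturday's / Sunday's / Monday's / Tuesday's / none)
- amount of intermediate at the outlet or at the end, in percent of the substrate put in, Saturday's
- amount of intermediate at the outlet or at the end, in percent of the substrate put in, Sunday's
- amount of intermediate at the outlet or at the end, in percent of the substrate put in, Monday's
- amount of intermediate at the outlet or at the end, in percent of the substrate put in, Tuesday's

At 6.00 h, the sum of intermediate and product, averaged over the earlier runs, gives a first-order loss of substrate of 0.303 h⁻¹, or one power of ten every 7.59 h. So green's intermediate curve leaves zero at that fraction of the charge per hour and bends near the half-life of substrate, 2.29 h; green reads 47 % at 2.50 h. Then it flattens, with green reading 64 % at 6.00 h and 63 % at 8.00 h.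

Tuesday's and Sunday's are charged with substrate at the start, so by 8.0 h this rate converts 91.1 % of it in each, and the split c(product)/c(intermediate) shares that out. The split rises with partner: at 6.00 h violet reads 0.481 and blue 0.176. Contact hours are the time integral of the converted share times c(partner) over 0.150 M, with partner counted as charged so far and nothing subtracted for losses. A closed flask at 0.150 M partner collects 4.99 h. Green's split as read at 8.00 h, 0.476, over those hours gives 0.0954 h⁻¹, the drain number: split per contact hour, with the drain on intermediate taken as pseudo-first-order in it at a given c(partner).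

Intermediate is then the converted share over one plus the split. Tuesday's gets 61.7 %. Sunday's steadily dosed partner collects 3.63 h, fewer hours than Tuesday's, which gives 67.7 %.

The forecast, holding that “partner stays scarce while intermediate builds”, chose Sunday's and gave 50 %, 56 % and 62 % for Saturday's, Monday's and Tuesday's, and for Sunday's 75 % (range 62 % to 83 %), above the reckoning here.

The flasks give 49.0 % on Saturday's, 67.1 % on Sunday's, 57.1 % on Monday's and 63.0 % on Tuesday's, so the best is Sunday's.

    substrate → intermediate (k = 8.60 × 10⁻⁵ s⁻¹)
    partner + intermediate ⇌ product (K = 12.0 M⁻¹, k = 2.34 × 10⁻⁴ M⁻¹ s⁻¹)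
    partner ⇌ dormant form (K = 0.254, k = 4.67 × 10⁻⁵ s⁻¹)

In Tuesday's, intermediate is made 4.36 times as fast as it is used up at 1.98 h, but that ratio stands at 0.844 by 8.00 h, each step taken net. Sunday's ends with 24.5 % product over 67.1 % intermediate, a split of 0.364, or 0.100 h⁻¹ per contact hour against the drain number 0.0954 h⁻¹. The neighbour of Tuesday's charged with 0.26 M partner collects 8.65 h, so the drain number gives a split of 0.825 and 49.9 % intermediate. That flask ends at 48.9 % intermediate and 42.7 % product.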